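**Assumption:** the sense of induction of the chiral phosphoric acid in step 7 cannot be derived with certainty for this pair of substrates; the acid enantiomer is chosen to deliver (2R,3S)-12, and the first run would show which one that is.

## Structural features

The target is a 3-O-methyl dihydroflavonol: benzene ring A is fused to a 2,3-dihydropyran-4-one ring C (a chroman-4-one), and ring B, a 2,3-dihydroxy-4-methoxyphenyl group, sits on C2. Ring A carries hydroxyls at C5 and C6 and a methoxy group at C7; C8 is unsubstituted. C2 (benzylic, bound to O1) and C3 (bound to the methoxy oxygen and to the C4 ketone) are adjacent stereocentres, both R, with the aryl and methoxy groups trans. Three points are fragile: C3 can epimerise by enolisation; the O1–C2 bond can open by β-elimination under base or by ionisation under acid, because the para methoxy and ortho oxygen of ring B stabilise a benzylic cation; and the two catechol-type diols are easily oxidised. The phenols are therefore unveiled last and base is avoided near the end. The real difficulty is to fix the absolute configuration of C3 while it already bears a methyl ether, since a late selective methylation among seven oxygens is unattractive, and to keep methylated and free phenolic oxygens apart. The C5 hydroxyl is peri to the C4 carbonyl, so it can travel as a methyl ether and be freed by chelation-assisted cleavage. The key step uses the fact that C3 is bound to three atoms of different origin (the methoxy oxygen, the C4 carbonyl carbon on ring A and the carbinol carbon C2 on ring B), so C3 can be the carbene carbon of a ring A diazomethyl ketone that takes up methanol and the ring B aldehyde in turn.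

## Logic of the disconnections

**15 from 14.** The three O–CH2Ph bonds (O6, O2', O3') and the O5–CH3 bond are re-formed in the backward sense. The oxidation-prone free phenols thus appear only in the last step, and one Lewis acid operation removes all four groups. The forward step must cleave the C5 methyl ether and spare those at C7, C4' and C3; chelation of boron between O5 and the C4 carbonyl is the basis for this.

**14 from 13.** The O1–C2 bond is cut. Ring C is opened to an acyclic β-hydroxy-α-methoxy ketone with a free ring A phenol, which turns a cyclic trans problem into an acyclic aldol problem. The closure displaces the carbinol oxygen, so C2 is inverted (S in 13 becomes R in 14) while C3 keeps R. Assigning the descriptors shows that the syn (2R,3S) aldol is the one required. The forward step must proceed by substitution with inversion and not by ionisation or elimination.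

**13 from 12.** Only the O–Si bond is re-formed. The ring A phenol must be masked during the carbenoid step, and a fluoride-labile group is removed without base strong enough for retro-aldol cleavage.

**12 from 8, 10 and 11.** The C2–C3 bond and the C3–O(methyl) bond are cut at the same carbon. This is the largest simplification of the route: both stereocentres, the C3 ether and the complete C6–C3–C6 skeleton come from two arenes and 11. The forward step must capture the ylide with 10 faster than it is protonated, and must deliver the syn relationship and one absolute sense.

**8 from 6.** The C=N2 bond is removed and the diazomethyl ketone becomes a methyl ketone. Transient trifluoroacetylation (7) followed by diazo transfer avoids diazomethane. The forward step must enolise a hindered ketone without moving the neighbouring silyl group.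

**6 from 5, and 5 from 4.** One O–Si and one O–CH2Ph bond are cut. The two hydroxyls of 4 differ because one is hydrogen-bonded to the ketone: the free one takes the benzyl group first, the chelated one the silyl group afterwards. In this order no benzyl ether meets the Lewis acid of the acylation.

**4 from 3.** The aryl–acyl bond is cut. In 3 the two free ring positions are equivalent and each is ortho to a hydroxyl, so the acylation has no regiochemical question.

**3 from 1.** The aryl–CHO bond is exchanged for aryl–OH (through 2). 1 already has the 1,2,3-trioxygen pattern with the middle oxygen free and the outer two methylated, which is the ring A pattern needed.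

**10 from 9.** Two O–CH2Ph bonds are cut. 9 carries the complete ring B oxygenation, so only protection is needed.

## Other disconnections considered

**Alternative 1:** The cut is O1–C8a, the aryl ether bond of ring C on the ring A side.
- Forward step: the catechol ketone A1, an anti (2R,3R) aldol with a free 2,3-dihydroxy-4-methoxyphenyl ring A and the benzyl-protected ring B, would be oxidised with Ag2O to its ortho-quinone. The carbinol oxygen would add in a 6-endo conjugate manner to the ring carbon ortho to the acyl group (the future C8a), and tautomerisation with a sodium dithionite work-up would give the 5,6-dihydroxychromanone A2, one hydrogenolysis from the target.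
- In its favour: the carbinol C–O bond is never broken, so C2 keeps its configuration and the cation-prone benzylic centre is spared a substitution. The 5,6-diol appears directly, without chelation-controlled demethylation. On these two points the alternative is the better plan.
- Against it: the acyl-substituted ortho-quinone is a strong and unselective electrophile, and a secondary alcohol is a weak partner for it. A2 is more electron-rich than A1 and can be oxidised further by the same reagent. The β-hydroxy ketone can cleave by retro-aldol reaction. A1 needs a free catechol on ring A beside a masked one on ring B.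
- Comparison: structurally it leaves the real problem untouched, since A1 still holds both stereocentres and the C3 ether and would need an enantioselective anti aldol of the same kind as the chosen key step. Mechanistically the ring closure has less close analogy than a Mitsunobu etherification. In step count the plans are about equal: one step after the key step instead of three, but extra steps before it for orthogonal protection.

**Alternative 2:** The cuts are C4a–C4, C4–C3 and O1–C2, with C4 coming from carbon monoxide.
- Forward step: the iodophenol A3 and the ring B alkyne A4 would be joined under carbon monoxide with PdCl2(PPh3)2 and an amine. Oxidative addition into the C–I bond, CO insertion, coupling of the acylpalladium with the alkyne and 6-endo addition of the phenol to the ynone would give the flavone A5.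
- In its favour: it is the most convergent assembly of the skeleton, every bond-forming event is well-established catalysis, the assembly has no stereochemical demand, and A3 derives from the same syringaldehyde-based phenol. On convergence and on the reliability of the skeletal bond formation it is the better plan.
- Against it: A5 has neither the C3 oxygen nor a stereocentre. C3 would have to be oxidised and methylated, and the tetrasubstituted, electron-rich C2=C3 bond then reduced enantioselectively to the trans isomer. Syn hydrogenation would give the cis isomer, so an epimerisation would be needed as well. 5-exo closure to an aurone competes in the annulation.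
- Comparison: it solves the easy part (the skeleton) and postpones the hard part (C3 and both centres). Its key step is mechanistically safer than the chosen one, but the steps after it are weaker, and at least four would follow the key step instead of three.

**Alternative 3:** The cut is C2–C3.
- Forward step: the diazoketone A6, in which O1 already carries the ring B benzyl group as an ether, would be treated with the appropriate enantiomer of Rh2(PTTL)4. The carbenoid at C3 would insert into the benzylic C–H bond beside O1 and close ring C to the (2S)-flavanone A7. The descriptor S describes the same spatial arrangement as R at C2 of the target, because C3 is a methylene group in A7.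
- In its favour: ring C and the C2 stereocentre arise in one catalytic step, the precursor is made by plain etherification with no silyl group and no Mitsunobu closure, and the C–H bond is doubly activated (benzylic and α to oxygen). On the directness of ring closure it is the better plan.
- Against it: A7 lacks the C3 oxygen, which would have to come from enolate oxidation and O-methylation, conditions under which a flavanone can open to the chalcone and lose C2. Attack of O1 on the carbenoid followed by [1,2]-shift of the very electron-rich benzyl group (leading to a benzofuranone) and aromatic cycloaddition compete with the six-membered insertion.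
- Comparison: both plans place a rhodium carbenoid at C3. The chosen plan lets it react with an external O–H group, the fastest carbenoid process, and sets the C3 oxygen and both centres together. Here the carbenoid must prefer a 1,6 C–H insertion over ether ylide formation. Three steps would follow the key step in both plans, so step economy is equal.

Key step: step 7

## Route

Step 1
Reactants: 1 syringaldehyde (4-hydroxy-3,5-dimethoxybenzaldehyde)
Product: 3 2,6-dimethoxybenzene-1,4-diol, via 4-hydroxy-3,5-dimethoxyphenyl formate 2 (not isolated)
Conditions: H2O2 (30% aq), NaOH, H2O, 0 °C to rt, N2; then HCl, Na2S2O4 wash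
Reagents that add atoms: hydrogen peroxide, OO
Why: Dakin oxidation: the hydroperoxide adduct of the para-hydroxybenzaldehyde rearranges by aryl migration to the formate 2, which the alkali hydrolyses in the same flask; exclusion of air and the dithionite wash should keep the electron-rich hydroquinone from going on to the quinone.

Step 2
Reactants: 3 2,6-dimethoxybenzene-1,4-diol
Product: 4 1-(3,6-dihydroxy-2,4-dimethoxyphenyl)ethan-1-one
Conditions: AcOH, BF3·OEt2, 80 °C; then aq NaOAc
Reagents that add atoms: acetic acid, CC(=O)O
Why: Friedel–Crafts C-acetylation of a strongly activated phenol; the two free ring positions of 3 are equivalent and each lies ortho to a hydroxyl, so one mono-ketone is expected, and the first acyl group deactivates the ring towards a second.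

Step 3
Reactants: 4 1-(3,6-dihydroxy-2,4-dimethoxyphenyl)ethan-1-one
Product: 5 1-[3-(benzyloxy)-6-hydroxy-2,4-dimethoxyphenyl]ethan-1-one
Conditions: BnBr (1.05 equiv), K2CO3, acetone, reflux
Reagents that add atoms: benzyl bromide, BrCc1ccccc1
Why: Williamson etherification; the C6 hydroxyl is held by a hydrogen bond to the ketone and is the poorer nucleophile, so one equivalent of halide should go to the C3 hydroxyl.

Step 4
Reactants: 5 1-[3-(benzyloxy)-6-hydroxy-2,4-dimethoxyphenyl]ethan-1-one
Product: 6 1-[3-(benzyloxy)-2,4-dimethoxy-6-{[tri(propan-2-yl)silyl]oxy}phenyl]ethan-1-one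
Conditions: iPr3SiOTf, 2,6-lutidine, CH2Cl2, 0 °C
Reagents that add atoms: tri(propan-2-yl)silyl trifluoromethanesulfonate, CC(C)[Si](OS(=O)(=O)C(F)(F)F)(C(C)C)C(C)C
Why: O-silylation of the chelated phenol with the reactive silyl triflate; the weak hindered base should not enolise the methyl ketone, and the bulky silyl group is chosen to survive the amide base of step 5 and to keep this oxygen from attacking the carbenoid in step 7.

Step 5
Reactants: 6 1-[3-(benzyloxy)-2,4-dimethoxy-6-{[tri(propan-2-yl)silyl]oxy}phenyl]ethan-1-one
Product: 8 1-[3-(benzyloxy)-2,4-dimethoxy-6-{[tri(propan-2-yl)silyl]oxy}phenyl]-2-diazoethan-1-one, via trifluoroacetylated diketone 7 (not isolated)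
Conditions: LiN(SiMe3)2, THF, −78 °C; CF3CO2CH2CF3; dilute HCl work-up; then 4-AcNHC6H4SO2N3, Et3N, H2O, MeCN, rt
Reagents that add atoms: 4-acetamidobenzenesulfonyl azide, CC(=O)Nc1ccc(cc1)S(=O)(=O)N=[N+]=[N-]; 2,2,2-trifluoroethyl trifluoroacetate, FC(F)(F)COC(=O)C(F)(F)F (its CF3CO group is carried by 7 only)
Why: Detrifluoroacetylative diazo transfer: Claisen trifluoroacetylation of the kinetic enolate makes the methylene acidic enough for Regitz-type transfer, and the adduct fragments with loss of the trifluoroacetyl group as the N-acylsulfonamide; no diazomethane is needed and a shelf-stable azide is used.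

Step 6
Reactants: 9 2,3-dihydroxy-4-methoxybenzaldehyde
Product: 10 2,3-bis(benzyloxy)-4-methoxybenzaldehyde
Conditions: BnBr (2.5 equiv), K2CO3, DMF, 60 °C
Reagents that add atoms: benzyl bromide, BrCc1ccccc1
Why: Double Williamson etherification; excess halide and warming are used because the C2 hydroxyl is hydrogen-bonded to the aldehyde.

Step 7
Reactants: 8 1-[3-(benzyloxy)-2,4-dimethoxy-6-{[tri(propan-2-yl)silyl]oxy}phenyl]-2-diazoethan-1-one; 11 methanol; 10 2,3-bis(benzyloxy)-4-methoxybenzaldehyde
Product: 12 (2R,3S)-1-[3-(benzyloxy)-2,4-dimethoxy-6-{[tri(propan-2-yl)silyl]oxy}phenyl]-3-[2,3-bis(benzyloxy)-4-methoxyphenyl]-3-hydroxy-2-methoxypropan-1-one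
Conditions: Rh2(OAc)4 (2 mol %), 3,3'-bis(2,4,6-triisopropylphenyl)-1,1'-binaphthalene-2,2'-diyl hydrogen phosphate (10 mol %, the enantiomer that delivers the drawn configuration), 4 Å MS, CH2Cl2, −20 °C; 8 and MeOH (1.2 equiv) added over 2 h to 10 (2 equiv)
Reagents that add atoms: none
Why: Rh2(OAc)4 decomposes 8 with loss of dinitrogen to a rhodium carbenoid at the future C3, and the oxygen of 11 adds to it to give a rhodium-associated oxonium ylide, a fleeting species of the catalytic cycle that does not accumulate and that, through a proton shift inside a five-membered hydrogen-bonded ring, is in equilibrium with the Z enol of the methoxy ketone. The chiral phosphoric acid should bind that enol through its phosphoryl oxygen and the carbonyl oxygen of 10 through its acidic proton, so that the future C2–C3 bond forms inside the chiral pocket before the enol tautomerises to the simple O–H insertion product. The closest known reaction type is the three-component aldol-type trapping of alcohol-derived oxonium ylides from diazo carbonyl compounds with aldehydes under dirhodium and chiral acid co-catalysis; a terminal diazomethyl aryl ketone and an electron-rich aldehyde are demanding members of that class. No ring is closed in this step. The methoxy-bearing centre (R, locant 2 of 12) is set by the enol face that the bound acid leaves open, and the carbinol centre (S, locant 3) by the aldehyde face presented in the cyclic acid-bridged transition state, the Z enol geometry translating into the syn relationship. The step needs intermolecular capture of 11 to beat attack of the ring A ortho oxygens on the carbenoid, and aldehyde capture to beat proton shift. The bulky silyl group on the ortho oxygen, the choice of methyl and not benzyl on the other ortho oxygen, slow addition of 8 and the excess of 10 are meant to secure this, and the ortho benzyloxy oxygen of 10 offers the acid a second point of binding.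

Step 8
Reactants: 12 (2R,3S)-1-[3-(benzyloxy)-2,4-dimethoxy-6-{[tri(propan-2-yl)silyl]oxy}phenyl]-3-[2,3-bis(benzyloxy)-4-methoxyphenyl]-3-hydroxy-2-methoxypropan-1-one
Product: 13 (2R,3S)-1-[3-(benzyloxy)-6-hydroxy-2,4-dimethoxyphenyl]-3-[2,3-bis(benzyloxy)-4-methoxyphenyl]-3-hydroxy-2-methoxypropan-1-one
Conditions: Bu4NF, AcOH (1:1), THF, 0 °C
Reagents that add atoms: none
Why: Fluoride cleavage of the aryl silyl ether; buffering with acetic acid should keep the medium from becoming basic enough for retro-aldol cleavage or for epimerisation of the methoxy-bearing carbon.

Step 9
Reactants: 13 (2R,3S)-1-[3-(benzyloxy)-6-hydroxy-2,4-dimethoxyphenyl]-3-[2,3-bis(benzyloxy)-4-methoxyphenyl]-3-hydroxy-2-methoxypropan-1-one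
Product: 14 (2R,3R)-6-(benzyloxy)-2-[2,3-bis(benzyloxy)-4-methoxyphenyl]-3,5,7-trimethoxy-2,3-dihydro-4H-1-benzopyran-4-one
Conditions: PPh3, DIAD, THF (0.01 M), 0 °C
Reagents that add atoms: none
Why: Intramolecular Mitsunobu etherification (6-exo-tet): the hydrogen-bonded phenol is acidic enough for the betaine, and its oxygen displaces the phosphonium-activated benzylic oxygen with inversion, so the S carbinol becomes R at C2 while C3 is untouched; the syn adduct should thus give the 2,3-trans ring.

Step 10
Reactants: 14 (2R,3R)-6-(benzyloxy)-2-[2,3-bis(benzyloxy)-4-methoxyphenyl]-3,5,7-trimethoxy-2,3-dihydro-4H-1-benzopyran-4-one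
Product: 15 (2R,3R)-2-(2,3-dihydroxy-4-methoxyphenyl)-5,6-dihydroxy-3,7-dimethoxy-2,3-dihydro-4H-1-benzopyran-4-one (CNP0075602.1)
Conditions: BCl3 (8 equiv), C6HMe5, CH2Cl2, −78 to 0 °C; then MeOH, H2O
Reagents that add atoms: none
Why: Lewis acid ether cleavage: the benzyl ethers should fall at low temperature with pentamethylbenzene as benzyl cation trap, and the C5 methyl ether next because boron chelates between O5 and the C4 carbonyl; the C7, C4' and C3 methyl ethers lack that six-membered chelate and should survive, and the acidic medium does not enolise C3.

## Compound list

1 | syringaldehyde (4-hydroxy-3,5-dimethoxybenzaldehyde) | COc1cc(C=O)cc(OC)c1O | starting material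
2 | 4-hydroxy-3,5-dimethoxyphenyl formate | O=COc1cc(OC)c(O)c(OC)c1 | intermediate
3 | 2,6-dimethoxybenzene-1,4-diol | COc1cc(O)cc(OC)c1O | intermediate
4 | 1-(3,6-dihydroxy-2,4-dimethoxyphenyl)ethan-1-one | CC(=O)c1c(O)cc(OC)c(O)c1OC | intermediate
5 | 1-[3-(benzyloxy)-6-hydroxy-2,4-dimethoxyphenyl]ethan-1-one | CC(=O)c1c(O)cc(OC)c(OCc2ccccc2)c1OC | intermediate
6 | 1-[3-(benzyloxy)-2,4-dimethoxy-6-{[tri(propan-2-yl)silyl]oxy}phenyl]ethan-1-one | CC(=O)c1c(OC)c(OCc2ccccc2)c(OC)cc1O[Si](C(C)C)(C(C)C)C(C)C | intermediate
7 | 1-[3-(benzyloxy)-2,4-dimethoxy-6-{[tri(propan-2-yl)silyl]oxy}phenyl]-4,4,4-trifluorobutane-1,3-dione | O=C(CC(=O)C(F)(F)F)c1c(OC)c(OCc2ccccc2)c(OC)cc1O[Si](C(C)C)(C(C)C)C(C)C | intermediate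
8 | 1-[3-(benzyloxy)-2,4-dimethoxy-6-{[tri(propan-2-yl)silyl]oxy}phenyl]-2-diazoethan-1-one | [N-]=[N+]=CC(=O)c1c(OC)c(OCc2ccccc2)c(OC)cc1O[Si](C(C)C)(C(C)C)C(C)C | intermediate
9 | 2,3-dihydroxy-4-methoxybenzaldehyde | COc1ccc(C=O)c(O)c1O | starting material
10 | 2,3-bis(benzyloxy)-4-methoxybenzaldehyde | COc1ccc(C=O)c(OCc2ccccc2)c1OCc1ccccc1 | intermediate
11 | methanol | CO | starting material
12 | (2R,3S)-1-[3-(benzyloxy)-2,4-dimethoxy-6-{[tri(propan-2-yl)silyl]oxy}phenyl]-3-[2,3-bis(benzyloxy)-4-methoxyphenyl]-3-hydroxy-2-methoxypropan-1-one | COc1ccc([C@H](O)[C@@H](OC)C(=O)c2c(OC)c(OCc3ccccc3)c(OC)cc2O[Si](C(C)C)(C(C)C)C(C)C)c(OCc2ccccc2)c1OCc1ccccc1 | intermediate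
13 | (2R,3S)-1-[3-(benzyloxy)-6-hydroxy-2,4-dimethoxyphenyl]-3-[2,3-bis(benzyloxy)-4-methoxyphenyl]-3-hydroxy-2-methoxypropan-1-one | COc1ccc([C@H](O)[C@@H](OC)C(=O)c2c(OC)c(OCc3ccccc3)c(OC)cc2O)c(OCc2ccccc2)c1OCc1ccccc1 | intermediate
14 | (2R,3R)-6-(benzyloxy)-2-[2,3-bis(benzyloxy)-4-methoxyphenyl]-3,5,7-trimethoxy-2,3-dihydro-4H-1-benzopyran-4-one | COc1ccc([C@H]2Oc3cc(OC)c(OCc4ccccc4)c(OC)c3C(=O)[C@@H]2OC)c(OCc2ccccc2)c1OCc1ccccc1 | intermediate
15 | (2R,3R)-2-(2,3-dihydroxy-4-methoxyphenyl)-5,6-dihydroxy-3,7-dimethoxy-2,3-dihydro-4H-1-benzopyran-4-one | COc1ccc([C@H]2Oc3cc(OC)c(O)c(O)c3C(=O)[C@@H]2OC)c(O)c1O | target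

## Step count and least certain steps

Total: 10 steps. Longest linear sequence: 9 steps (1 to 15 through steps 1–5 and 7–10); step 6 is a one-step branch.

**Step 7 (key step).** The most likely failure is proton transfer within the ylide outrunning C–C bond formation, because 10 is deactivated by three donor oxygens and hindered by its ortho substituent; the result would be formal O–H insertion. Capture of the carbenoid by the ortho methoxy oxygen of ring A, and incomplete syn or facial selectivity, are further possibilities. Fallback (from 8, back at 12): 8 and 11 would be combined with Rh2(OAc)4 alone to give 1-[3-(benzyloxy)-2,4-dimethoxy-6-{[tri(propan-2-yl)silyl]oxy}phenyl]-2-methoxyethan-1-one F1, which is also what a failed three-component run leaves behind, so that material is not lost. F1 would then be converted with diisopinocampheylboron triflate and iPr2NEt into its Z boron enolate and added to 10 at −78 °C. This is a reagent-controlled syn aldol through a closed chair transition state, with the antipode of the terpene ligand chosen to give the (2R,3S) series, and it returns to 12.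

**Step 9.** The phosphonium-activated carbinol may ionise, since the para methoxy and ortho oxygen of ring B stabilise the cation, with loss of clean inversion; elimination to the enone followed by non-selective re-addition of the phenol is also possible. Fallback (from 13, back at 14, no new compound): the closure would be run as an acid-mediated dehydrative cyclisation (catalytic TsOH, CH2Cl2, rt) that deliberately goes through the benzylic cation. The configuration at C2 is then set by the C3 centre under thermodynamic control in favour of the trans ring, and the carbinol configuration no longer matters.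

**Step 10.** Ether cleavage may go too far: the C7 or C4' methyl ether next to a newly formed boron aryloxide, or the C3 methyl ether, could be lost, and ring C could open at O1–C2 under the Lewis acid. Fallback (from 14, back at 15): chelation-controlled demethylation alone with MgI2 etherate in toluene would give (2R,3R)-6-(benzyloxy)-2-[2,3-bis(benzyloxy)-4-methoxyphenyl]-5-hydroxy-3,7-dimethoxy-2,3-dihydro-4H-1-benzopyran-4-one F2. The benzyl groups would then be removed by neutral hydrogenolysis (H2, Pd(OH)2 on carbon, EtOAc) to give 15.

**Step 5.** Trifluoroacetylation of the crowded enolate may be incomplete, the silyl group may migrate to the enolate oxygen, or the silyl ether may be lost in the aqueous amine stage. Fallback (from 6, back at 8): the kinetic lithium enolate (LiN(SiMe3)2, THF, −78 °C) would be brominated with N-bromosuccinimide to give 1-[3-(benzyloxy)-2,4-dimethoxy-6-{[tri(propan-2-yl)silyl]oxy}phenyl]-2-bromoethan-1-one F3. F3 would be converted into 8 with N,N'-ditosylhydrazine and DBU in THF at 0 °C (displacement of bromide, then double sulfinate elimination).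

**Step 3.** Both hydroxyls may be alkylated, or the hydroquinone-type 4 may be oxidised by air under basic conditions. Fallback (from 1, back at 5): the order would be changed. 1 would be benzylated first (BnBr, K2CO3, DMF) to 4-(benzyloxy)-3,5-dimethoxybenzaldehyde F4. Baeyer–Villiger oxidation with mCPBA would give 4-(benzyloxy)-3,5-dimethoxyphenyl formate F5, and hydrolysis (aq NaOH, THF) would give 4-(benzyloxy)-3,5-dimethoxyphenol F6, whose two free ring positions are again equivalent. C-acetylation (AcOH, BF3·OEt2, at the lowest temperature that suffices) would give 5. The benzyl ether then has to survive the Lewis acid, which is why this order is only the fallback.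

## Further compounds

F1 | step 7 | 1-[3-(benzyloxy)-2,4-dimethoxy-6-{[tri(propan-2-yl)silyl]oxy}phenyl]-2-methoxyethan-1-one | COCC(=O)c1c(OC)c(OCc2ccccc2)c(OC)cc1O[Si](C(C)C)(C(C)C)C(C)C
F0 | step 9 | none | none
F2 | step 10 | (2R,3R)-6-(benzyloxy)-2-[2,3-bis(benzyloxy)-4-methoxyphenyl]-5-hydroxy-3,7-dimethoxy-2,3-dihydro-4H-1-benzopyran-4-one | COc1ccc([C@H]2Oc3cc(OC)c(OCc4ccccc4)c(O)c3C(=O)[C@@H]2OC)c(OCc2ccccc2)c1OCc1ccccc1
F3 | step 5 | 1-[3-(benzyloxy)-2,4-dimethoxy-6-{[tri(propan-2-yl)silyl]oxy}phenyl]-2-bromoethan-1-one | BrCC(=O)c1c(OC)c(OCc2ccccc2)c(OC)cc1O[Si](C(C)C)(C(C)C)C(C)C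
F4 | step 3 | 4-(benzyloxy)-3,5-dimethoxybenzaldehyde | COc1cc(C=O)cc(OC)c1OCc1ccccc1
F5 | step 3 | 4-(benzyloxy)-3,5-dimethoxyphenyl formate | O=COc1cc(OC)c(OCc2ccccc2)c(OC)c1
F6 | step 3 | 4-(benzyloxy)-3,5-dimethoxyphenol | COc1cc(O)cc(OC)c1OCc1ccccc1
A1 | alternative 1 | (2R,3R)-3-[2,3-bis(benzyloxy)-4-methoxyphenyl]-1-(2,3-dihydroxy-4-methoxyphenyl)-3-hydroxy-2-methoxypropan-1-one | COc1ccc([C@@H](O)[C@@H](OC)C(=O)c2ccc(OC)c(O)c2O)c(OCc2ccccc2)c1OCc1ccccc1
A2 | alternative 1 | (2R,3R)-2-[2,3-bis(benzyloxy)-4-methoxyphenyl]-5,6-dihydroxy-3,7-dimethoxychroman-4-one | COc1ccc([C@H]2Oc3cc(OC)c(O)c(O)c3C(=O)[C@@H]2OC)c(OCc2ccccc2)c1OCc1ccccc1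
A3 | alternative 2 | 4-(benzyloxy)-2-iodo-3,5-dimethoxyphenol | COc1cc(O)c(I)c(OC)c1OCc1ccccc1
A4 | alternative 2 | 2,3-bis(benzyloxy)-1-ethynyl-4-methoxybenzene | C#Cc1ccc(OC)c(OCc2ccccc2)c1OCc1ccccc1
A5 | alternative 2 | 6-(benzyloxy)-2-[2,3-bis(benzyloxy)-4-methoxyphenyl]-5,7-dimethoxy-4H-chromen-4-one | COc1ccc(-c2cc(=O)c3c(OC)c(OCc4ccccc4)c(OC)cc3o2)c(OCc2ccccc2)c1OCc1ccccc1
A6 | alternative 3 | 1-[3-(benzyloxy)-6-{[2,3-bis(benzyloxy)-4-methoxyphenyl]methoxy}-2,4-dimethoxyphenyl]-2-diazoethan-1-one | [N-]=[N+]=CC(=O)c1c(OC)c(OCc2ccccc2)c(OC)cc1OCc1ccc(OC)c(OCc2ccccc2)c1OCc1ccccc1
A7 | alternative 3 | (2S)-6-(benzyloxy)-2-[2,3-bis(benzyloxy)-4-methoxyphenyl]-5,7-dimethoxychroman-4-one | COc1ccc([C@H]2Oc3cc(OC)c(OCc4ccccc4)c(OC)c3C(=O)C2)c(OCc2ccccc2)c1OCc1ccccc1
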